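## The problem

The target is a 1-aryltetralin cyclolignan. Ring A is a pentasubstituted benzo ring (OMe at C6 and C8, free OH at C7) fused through C4a and C8a to the carbocycle ring B. Ring B carries a 4-hydroxy-3-methoxyphenyl group at C1, hydroxymethyl groups at C2 (C9) and C3 (C10), and a benzylic CH2 at C4. The three contiguous stereocentres C1 (R), C2 (S) and C3 (S) are mutually trans, and C1 is a doubly benzylic methine crowded by the peri methoxy group at C8. Only C1 needs absolute control: with C9 at the ester level C2 is epimerisable and can settle trans to the C1 aryl group, and a C9 hydroxyl on C2 can then steer hydrogen onto one face of a C3=C4 alkene to fix C3. The two phenols are electron-rich and oxidisable, the para-oxygenated benzylic C1 centre can ionise under strong acid, and the 1,4-diol can close to a tetrahydrofuran, so the phenols stay masked until a final neutral deprotection and acidic steps are kept mild. The feature that makes the key step possible is that C2 is alpha to C9 while C3 can be a trigonal carbon of a C3=C4 styrene anchored at C4a. A C9 ester enolate at C2 and a halide at C3, hanging from the adjacent ring A carbons C8a and C4a, can then be joined as the sixth bond of ring B.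

## Retrosynthesis

**Oxidation level and protecting groups.** Target 18 comes from tribenzyl ether 17 by cutting three O–CH2Ph bonds. 17 comes from dihydronaphthalene alcohol 16 by adding hydrogen across C3=C4, and 16 from tert-butyl ester 15 by reducing C9. None of these is a skeletal cut, but together they put the last stereocentre (C3) under control of the C9 hydroxyl on C2 and reduce the problem to a 1,2-dihydronaphthalene with two stereocentres. The forward reactions must reduce a hindered ester without disturbing the allylic C2 centre, and must deliver hydrogen to the alkene face on which C9 lies.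

**C2–C3.** In 15 this bond joins an ester alpha-carbon to an alkene carbon; cutting it gives the acyclic bromide 13 (the forward reaction passes through dienolate 14). Cuts at C1–C8a or C1–aryl would create C1 from a benzylic cation, and a double cut at C1–C2/C3–C4 would need an o-quinodimethane. The C2–C3 cut instead leaves C1 as a preformed, configurationally stable centre and asks of ring A only two ortho substituents. Precursor 13 has no ring B and one stereocentre instead of two. The forward reaction must couple a tert-butyl ester enolate with a (Z)-vinyl bromide on palladium faster than the base attacks the bromide, and must leave C2 trans to the C1 aryl group.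

**C3=C4.** The bromoalkene of 13 is traced through alcohol 12 and ethyl ester 11 to aldehyde 9 and bromo ylide 10 by cutting the C3=C4 double bond. This is preferred to building the alkene from an alkyne because the stabilised ylide 10 delivers C3, its bromine and C10 in one reagent and places bromine cis to ring A, the only geometry from which ring B can close. Aldehyde 9 is simpler by three carbons and the halogen. The forward sequence needs a (Z)-selective olefination, reduction of the conjugated ethyl ester beside the tert-butyl ester, and an O-benzylation.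

**C1–aryl.** Aldehyde 9 arises by hydrolysis of dioxolane 8, and 8 is cut between C1 and the pendant aryl group into cinnamate 6 and boronic acid 7. The neighbouring cut at C1–C8a (ring A as nucleophile onto a ferulate) would need a doubly ortho-substituted arylboron reagent that loses boron easily; here 7 is unhindered and the hindrance stays in the acceptor. Cinnamate 6 is achiral, so the absolute configuration of the whole synthesis rests on this one catalytic step. It must add the aryl group to one enantiotopic face of a congested (E)-enoate and tolerate the acetal.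

**C1–C8a and ring A.** Cinnamate 6 is cut at C1–C8a into aryl bromide 4 and tert-butyl acrylate 5. Bromide 4 comes from aldehyde 3 by acetalisation, 3 from benzyl ether 2 by bromination, and 2 from syringaldehyde 1. Syringaldehyde already has the C6/C7/C8 oxygen pattern and its formyl carbon becomes C4. Only the bromine at the future C8a has to be added, and the two free ring positions are equivalent. The forward reactions are an etherification, an aromatic bromination, an acetalisation and a Heck coupling at a doubly ortho-substituted bromide.

## Roads not taken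

**Alternative 1:** Lactol bis-arylation.
- **Cut:** C1–C8a and C1–aryl, both at an oxidised C1. The precursor is lactol A1 (a 3,4-cis tetrahydrofuran-2-ol carrying the ring A benzyl group and C9 as a benzyl ether), with guaiacol A2 as the second arene.
- **Forward key step:** Sc(OTf)3 in a fluorinated alcohol ionises A1. Friedel–Crafts closure at C8a gives a bridged benzylic ether, which ionises again and is captured by A2 para to its hydroxyl, giving A3, the target but for two benzyl ethers.
- **Merits:** two C–C bonds and ring B form in one flask, and C2 and C3 come from a butyrolactone. The route is convergent and clearly shorter than the chosen one. Attack anti to the C2 substituent should favour the 1,2-trans product, as is usual in aryltetralin cyclisations.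
- **Weak points:** C1 is made from a benzylic cation twice, beside the peri C8 methoxy group. A2 can react ortho as well as para, and more than once. Benzyl ethers on electron-rich rings can transfer benzyl cations in so ionising a medium. A1 itself needs two stereocentres built enantioselectively with C9 and C10 differentiated.
- **Comparison:** Alternative 1 is better in step count and convergence. The chosen plan sets against this a catalyst-controlled C1 that is never ionised afterwards, and a separate control element for each stereocentre.

**Alternative 2:** Photoenol Diels–Alder with a chiral fumarate.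
- **Cut:** C1–C2 and C3–C4.
- **Forward key step:** irradiation of benzophenone A4 causes photoenolisation, and the resulting diene is trapped by bis-lactate fumarate A5 to give hydroxy tetralin A6.
- **Merits:** two bonds and ring B in one step, 2,3-trans from the (E)-dienophile, and a commercially available auxiliary. Both C9 and C10 stay at the ester level, so C2 and C3 can both be corrected by epimerisation. This is an advantage over the chosen plan, where C3 depends on one directed hydrogenation.
- **Weak points:** the carbonyl of A4 lies between an ortho methyl and an ortho methoxy group on a strongly donating ring, so it is twisted and electron-rich, a poor case for hydrogen abstraction. Face selectivity of a short-lived photoenol towards A5 is uncertain. A6 carries a tertiary hydroxyl at C1 that must be removed reductively through the C1 cation, which re-opens the C1 configuration and costs steps, as does removal of two lactates.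
- **Comparison:** Alternative 2 reaches ring B faster. The chosen plan sets against it a C1–H centre made directly by a predictable catalytic step, and no photochemistry or deoxygenation.

**Alternative 3:** One-carbon ring expansion of a Nazarov indanone.
- **Cut:** C4–C4a and C3–C4 (C4 inserted), after a five-membered ring has been made.
- **Forward key step:** indanone A7 is treated with trimethylsilyldiazomethane A8 and BF3·OEt2. The aryl carbon C4a migrates and the ring grows to tetralone A9 with its ketone at C3.
- **Merits:** the Nazarov cyclisation gives the trans indanone reliably, C2 stays epimerisable next to the ketone (the same thermodynamic control the chosen plan uses), and the ring-forming stage uses simple reagents and no precious metal.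
- **Weak points:** migration of the substituted alkyl carbon C2 competes with aryl migration. A9 is a 2-tetralone, enolisable on both sides and air-sensitive. C10 is still missing and must be added at the ketone (methylenation, then hydroboration), with a new selectivity question at C3. An enantioselective Nazarov reaction for this substrate is not general.
- **Comparison:** Alternative 3 is comparable in its control of C2. The chosen plan brings C10 in with the vinyl bromide, so no carbon is added after ring closure, and takes its absolute configuration from a standard asymmetric conjugate addition.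

Key step: step 9

Assumption (stereochemical model): the monovalent rhodium/(S)-BINAP catalyst is taken to deliver the aryl group to the alpha-si face of the (E)-enoate, its usual preference for acyclic (E)-enoates, which corresponds to (R) at C1.

## Route

Step 1
Reactants: 1 syringaldehyde (4-hydroxy-3,5-dimethoxybenzaldehyde)
Product: 2 4-(benzyloxy)-3,5-dimethoxybenzaldehyde
Conditions: BnBr, K2CO3, DMF, 60 °C
Reagents that add atoms: benzyl bromide, BrCc1ccccc1
Why: Williamson ether synthesis on the phenoxide; the benzyl ether masks the C7 oxygen through all basic, reductive and palladium steps and leaves with the other benzyl groups in the last step.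

Step 2
Reactants: 2 4-(benzyloxy)-3,5-dimethoxybenzaldehyde
Product: 3 4-(benzyloxy)-2-bromo-3,5-dimethoxybenzaldehyde
Conditions: NBS (1.05 equiv), MeCN, rt → 50 °C, dark
Reagents that add atoms: N-bromosuccinimide, O=C1CCC(=O)N1Br
Why: Electrophilic aromatic bromination; the two free positions are equivalent and each is ortho to one methoxy group and para to the other, as in the standard bromination of 3,4,5-trimethoxybenzaldehyde, and one equivalent limits dibromination.

Step 3
Reactants: 3 4-(benzyloxy)-2-bromo-3,5-dimethoxybenzaldehyde
Product: 4 2-[4-(benzyloxy)-2-bromo-3,5-dimethoxyphenyl]-1,3-dioxolane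
Conditions: HOCH2CH2OH, TsOH·H2O (cat.), toluene, reflux, azeotropic removal of water
Reagents that add atoms: ethylene glycol, OCCO
Why: Acid-catalysed acetalisation; it is done before the acrylate is attached because an ortho-formyl cinnamate is prone to oxa-Michael ring closure during acetal formation, and because a free aldehyde could capture the aryl–rhodium species in step 5.

Step 4
Reactants: 4 2-[4-(benzyloxy)-2-bromo-3,5-dimethoxyphenyl]-1,3-dioxolane; 5 tert-butyl acrylate
Product: 6 tert-butyl (2E)-3-[3-(benzyloxy)-6-(1,3-dioxolan-2-yl)-2,4-dimethoxyphenyl]prop-2-enoate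
Conditions: Pd2(dba)3 (cat.), [HP(t-Bu)3]BF4 (cat.), Cy2NMe, dioxane, 100 °C
Reagents that add atoms: none
Why: Mizoroki–Heck reaction forming the C1–C8a bond; the bulky electron-rich phosphine is chosen because the bromide has two ortho substituents on an electron-rich ring, and syn insertion followed by syn beta-hydride elimination gives the (E)-cinnamate.

Step 5
Reactants: 6 tert-butyl (2E)-3-[3-(benzyloxy)-6-(1,3-dioxolan-2-yl)-2,4-dimethoxyphenyl]prop-2-enoate; 7 [4-(benzyloxy)-3-methoxyphenyl]boronic acid
Product: 9 tert-butyl (3R)-3-[4-(benzyloxy)-3-methoxyphenyl]-3-[3-(benzyloxy)-6-formyl-2,4-dimethoxyphenyl]propanoate, via dioxolane adduct 8 (not isolated)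
Conditions: [Rh(acac)(C2H4)2] (cat.), (S)-BINAP, 7 (3 equiv), dioxane/H2O (10:1), 100 °C; then 1 M HCl, THF, rt
Reagents that add atoms: water, O
Why: Hayashi–Miyaura asymmetric 1,4-addition: the aryl–rhodium species from 7 inserts the enoate and the rhodium enolate is hydrolysed, and with (S)-BINAP the aryl group should arrive on the alpha-si face, which sets C1 as (R). The neutral aqueous medium leaves dioxolane and tert-butyl ester intact, and the dilute acid of the second stage frees the formyl group (its oxygen from water) without cleaving the tert-butyl ester.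

Step 6
Reactants: 9 tert-butyl (3R)-3-[4-(benzyloxy)-3-methoxyphenyl]-3-[3-(benzyloxy)-6-formyl-2,4-dimethoxyphenyl]propanoate; 10 ethyl 2-bromo-2-(triphenyl-λ5-phosphanylidene)acetate
Product: 11 tert-butyl (3R)-3-[4-(benzyloxy)-3-methoxyphenyl]-3-{3-(benzyloxy)-6-[(1Z)-2-bromo-3-ethoxy-3-oxoprop-1-en-1-yl]-2,4-dimethoxyphenyl}propanoate
Conditions: toluene, 80 °C
Reagents that add atoms: none
Why: Wittig olefination with a stabilised alpha-bromo ylide, which brings in C3, its bromine and C10 at once; such ylides place the ester trans to the aryl group, so bromine ends cis to ring A ((Z)), the geometry that ring closure requires.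

Step 7
Reactants: 11 tert-butyl (3R)-3-[4-(benzyloxy)-3-methoxyphenyl]-3-{3-(benzyloxy)-6-[(1Z)-2-bromo-3-ethoxy-3-oxoprop-1-en-1-yl]-2,4-dimethoxyphenyl}propanoate
Product: 12 tert-butyl (3R)-3-[4-(benzyloxy)-3-methoxyphenyl]-3-{3-(benzyloxy)-6-[(1Z)-2-bromo-3-hydroxyprop-1-en-1-yl]-2,4-dimethoxyphenyl}propanoate
Conditions: i-Bu2AlH (2.2 equiv), CH2Cl2, −78 °C; aq. potassium sodium tartrate
Reagents that add atoms: none
Why: 1,2-Reduction of the conjugated ethyl ester to the allylic alcohol; at −78 °C the hindered, saturated tert-butyl ester is attacked far more slowly, and the C–Br bond and alkene geometry are not touched by the aluminium hydride.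

Step 8
Reactants: 12 tert-butyl (3R)-3-[4-(benzyloxy)-3-methoxyphenyl]-3-{3-(benzyloxy)-6-[(1Z)-2-bromo-3-hydroxyprop-1-en-1-yl]-2,4-dimethoxyphenyl}propanoate
Product: 13 tert-butyl (3R)-3-[4-(benzyloxy)-3-methoxyphenyl]-3-{3-(benzyloxy)-6-[(1Z)-3-(benzyloxy)-2-bromoprop-1-en-1-yl]-2,4-dimethoxyphenyl}propanoate
Conditions: NaH (1.1 equiv), BnBr, Bu4NI (cat.), THF/DMF, 0 °C → rt
Reagents that add atoms: benzyl bromide, BrCc1ccccc1
Why: Williamson ether synthesis; the alkoxide forms much faster than the ester enolate with a slight excess of hydride. The benzyl ether removes an acidic OH from the key step, leaves the C9 hydroxyl as the only directing group in step 11, and is cleaved with the aryl benzyl ethers in step 12.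

Step 9
Reactants: 13 tert-butyl (3R)-3-[4-(benzyloxy)-3-methoxyphenyl]-3-{3-(benzyloxy)-6-[(1Z)-3-(benzyloxy)-2-bromoprop-1-en-1-yl]-2,4-dimethoxyphenyl}propanoate
Product: 15 tert-butyl (1R,2S)-7-(benzyloxy)-1-[4-(benzyloxy)-3-methoxyphenyl]-3-[(benzyloxy)methyl]-6,8-dimethoxy-1,2-dihydronaphthalene-2-carboxylate, via lithium dienolate 14 (not isolated)
Conditions: Pd2(dba)3 (cat.), [HP(t-Bu)3]BF4 (cat.), LiN(SiMe3)2 (2.5 equiv), toluene, rt → 50 °C; then t-BuOH (excess), rt; aq. NH4Cl
Reagents that add atoms: none
Why: LiN(SiMe3)2 turns the tert-butyl ester into its lithium enolate while zerovalent palladium inserts into the vinyl C3–Br bond with retention; exchange of bromide for the enolate gives a seven-membered C,C-palladacycle, and reductive elimination forms C2–C3. The closest known reaction type is the palladium-catalysed intramolecular alpha-alkenylation of ketone, ester and nitrile enolates with vinyl halides, together with the intermolecular coupling of tert-butyl ester enolates with vinyl bromides under this ligand and base. Ring B closes as a six-membered ring by C(sp3)–C(sp2) reductive elimination with C3=C4 ending inside the ring, which is possible only because bromine is cis to ring A. The product is more acidic than 13 and rests as dienolate 14, which is why more than two equivalents of base are used. A direct aqueous quench would protonate C2 anti to the pseudoaxial C1 aryl group and favour the cis ester, so tert-butanol is added first: LiOt-Bu/t-BuOH exchanges the C2 proton reversibly and C2 should settle trans to the aryl group, the diaxial arrangement that relieves the peri interaction with the C8 methoxy group and the allylic strain with the C3 substituent. The dienolate is protonated faster at C2 than at C4, so C2 should equilibrate before the double bond leaves conjugation with ring A, and the non-acidic C1 keeps its configuration. Alkenylation is favoured over Claisen condensation by the tert-butyl ester and by the intramolecular capture on palladium, and 13 has no second enolisable site.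

Step 10
Reactants: 15 tert-butyl (1R,2S)-7-(benzyloxy)-1-[4-(benzyloxy)-3-methoxyphenyl]-3-[(benzyloxy)methyl]-6,8-dimethoxy-1,2-dihydronaphthalene-2-carboxylate
Product: 16 [(1R,2S)-7-(benzyloxy)-1-[4-(benzyloxy)-3-methoxyphenyl]-3-[(benzyloxy)methyl]-6,8-dimethoxy-1,2-dihydronaphthalen-2-yl]methanol
Conditions: LiAlH4, THF, 0 °C → rt
Reagents that add atoms: none
Why: Hydride reduction of the ester to the C9 primary alcohol; starting cold lets reduction outrun any base-induced epimerisation at C2, and benzyl ethers and the styrene are inert to the reagent.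

Step 11
Reactants: 16 [(1R,2S)-7-(benzyloxy)-1-[4-(benzyloxy)-3-methoxyphenyl]-3-[(benzyloxy)methyl]-6,8-dimethoxy-1,2-dihydronaphthalen-2-yl]methanol
Product: 17 [(1R,2S,3S)-7-(benzyloxy)-1-[4-(benzyloxy)-3-methoxyphenyl]-3-[(benzyloxy)methyl]-6,8-dimethoxy-1,2,3,4-tetrahydronaphthalen-2-yl]methanol
Conditions: [Ir(cod)(PCy3)(py)]PF6 (cat.), H2 (1 atm), CH2Cl2, rt
Reagents that add atoms: none
Why: Hydroxyl-directed homogeneous hydrogenation: the C9 hydroxyl on C2 binds the cationic iridium centre, so both hydrogens should reach C3=C4 from the face on which C9 lies and the benzyloxymethyl group at C3 ends trans to C9 (3S). This overrides the steric preference for addition anti to the C2 substituent, and the catalyst does not hydrogenolyse benzyl ethers.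

Step 12
Reactants: 17 [(1R,2S,3S)-7-(benzyloxy)-1-[4-(benzyloxy)-3-methoxyphenyl]-3-[(benzyloxy)methyl]-6,8-dimethoxy-1,2,3,4-tetrahydronaphthalen-2-yl]methanol
Product: 18 [(1R,2S,3S)-7-hydroxy-1-(4-hydroxy-3-methoxyphenyl)-3-(hydroxymethyl)-6,8-dimethoxy-1,2,3,4-tetrahydronaphthalen-2-yl]methanol (the target)
Conditions: H2 (1 atm), Pd/C, EtOAc/MeOH, rt
Reagents that add atoms: none
Why: Hydrogenolysis of the two aryl benzyl ethers and the alkyl benzyl ether under neutral conditions; no stereocentre is involved and the free phenols appear only in the last step.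

## Compound list

1 | syringaldehyde (4-hydroxy-3,5-dimethoxybenzaldehyde) | COc1cc(C=O)cc(OC)c1O | starting material
2 | 4-(benzyloxy)-3,5-dimethoxybenzaldehyde | COc1cc(C=O)cc(OC)c1OCc1ccccc1 | intermediate
3 | 4-(benzyloxy)-2-bromo-3,5-dimethoxybenzaldehyde | COc1cc(C=O)c(Br)c(OC)c1OCc1ccccc1 | intermediate
4 | 2-[4-(benzyloxy)-2-bromo-3,5-dimethoxyphenyl]-1,3-dioxolane | COc1cc(C2OCCO2)c(Br)c(OC)c1OCc1ccccc1 | intermediate
5 | tert-butyl acrylate | C=CC(=O)OC(C)(C)C | starting material
6 | tert-butyl (2E)-3-[3-(benzyloxy)-6-(1,3-dioxolan-2-yl)-2,4-dimethoxyphenyl]prop-2-enoate | COc1cc(C2OCCO2)c(/C=C/C(=O)OC(C)(C)C)c(OC)c1OCc1ccccc1 | intermediate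
7 | [4-(benzyloxy)-3-methoxyphenyl]boronic acid | COc1cc(B(O)O)ccc1OCc1ccccc1 | starting material
8 | tert-butyl (3R)-3-[4-(benzyloxy)-3-methoxyphenyl]-3-[3-(benzyloxy)-6-(1,3-dioxolan-2-yl)-2,4-dimethoxyphenyl]propanoate (dioxolane adduct, formed in the flask) | COc1cc([C@@H](CC(=O)OC(C)(C)C)c2c(C3OCCO3)cc(OC)c(OCc3ccccc3)c2OC)ccc1OCc1ccccc1 | intermediate
9 | tert-butyl (3R)-3-[4-(benzyloxy)-3-methoxyphenyl]-3-[3-(benzyloxy)-6-formyl-2,4-dimethoxyphenyl]propanoate | COc1cc([C@@H](CC(=O)OC(C)(C)C)c2c(C=O)cc(OC)c(OCc3ccccc3)c2OC)ccc1OCc1ccccc1 | intermediate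
10 | ethyl 2-bromo-2-(triphenyl-λ5-phosphanylidene)acetate | CCOC(=O)C(Br)=P(c1ccccc1)(c1ccccc1)c1ccccc1 | starting material
11 | tert-butyl (3R)-3-[4-(benzyloxy)-3-methoxyphenyl]-3-{3-(benzyloxy)-6-[(1Z)-2-bromo-3-ethoxy-3-oxoprop-1-en-1-yl]-2,4-dimethoxyphenyl}propanoate | COc1cc([C@@H](CC(=O)OC(C)(C)C)c2c(/C=C(\Br)C(=O)OCC)cc(OC)c(OCc3ccccc3)c2OC)ccc1OCc1ccccc1 | intermediate
12 | tert-butyl (3R)-3-[4-(benzyloxy)-3-methoxyphenyl]-3-{3-(benzyloxy)-6-[(1Z)-2-bromo-3-hydroxyprop-1-en-1-yl]-2,4-dimethoxyphenyl}propanoate | COc1cc([C@@H](CC(=O)OC(C)(C)C)c2c(/C=C(\Br)CO)cc(OC)c(OCc3ccccc3)c2OC)ccc1OCc1ccccc1 | intermediate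
13 | tert-butyl (3R)-3-[4-(benzyloxy)-3-methoxyphenyl]-3-{3-(benzyloxy)-6-[(1Z)-3-(benzyloxy)-2-bromoprop-1-en-1-yl]-2,4-dimethoxyphenyl}propanoate | COc1cc([C@@H](CC(=O)OC(C)(C)C)c2c(/C=C(\Br)COCc3ccccc3)cc(OC)c(OCc3ccccc3)c2OC)ccc1OCc1ccccc1 | intermediate
14 | lithium dienolate of 15 (C2=C9 enolate conjugated with C3=C4, formed in the flask) | [Li+].COc1cc([C@@H]2c3c(cc(OC)c(OCc4ccccc4)c3OC)C=C(COCc3ccccc3)C2=C([O-])OC(C)(C)C)ccc1OCc1ccccc1 | intermediate
15 | tert-butyl (1R,2S)-7-(benzyloxy)-1-[4-(benzyloxy)-3-methoxyphenyl]-3-[(benzyloxy)methyl]-6,8-dimethoxy-1,2-dihydronaphthalene-2-carboxylate | COc1cc([C@@H]2c3c(cc(OC)c(OCc4ccccc4)c3OC)C=C(COCc3ccccc3)[C@H]2C(=O)OC(C)(C)C)ccc1OCc1ccccc1 | intermediate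
16 | [(1R,2S)-7-(benzyloxy)-1-[4-(benzyloxy)-3-methoxyphenyl]-3-[(benzyloxy)methyl]-6,8-dimethoxy-1,2-dihydronaphthalen-2-yl]methanol | COc1cc([C@@H]2c3c(cc(OC)c(OCc4ccccc4)c3OC)C=C(COCc3ccccc3)[C@H]2CO)ccc1OCc1ccccc1 | intermediate
17 | [(1R,2S,3S)-7-(benzyloxy)-1-[4-(benzyloxy)-3-methoxyphenyl]-3-[(benzyloxy)methyl]-6,8-dimethoxy-1,2,3,4-tetrahydronaphthalen-2-yl]methanol | COc1cc([C@@H]2c3c(cc(OC)c(OCc4ccccc4)c3OC)C[C@H](COCc3ccccc3)[C@H]2CO)ccc1OCc1ccccc1 | intermediate
18 | [(1R,2S,3S)-7-hydroxy-1-(4-hydroxy-3-methoxyphenyl)-3-(hydroxymethyl)-6,8-dimethoxy-1,2,3,4-tetrahydronaphthalen-2-yl]methanol | COc1cc([C@@H]2c3c(cc(OC)c(O)c3OC)C[C@H](CO)[C@H]2CO)ccc1O | target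

## Step count and least certain steps

Total: 12 steps. Longest linear sequence: 12 steps (1 → 18).

**Step 9 (key step).**
- **Risk:** loss of the vinyl bromide before coupling, either by base-induced elimination of HBr (the C4–H is anti to bromine) or by beta-alkoxide elimination from the alkenylpalladium intermediate. The alcohol quench could also leave C2 incompletely equilibrated, or let the double bond drift to C2=C3.
- **Fallback:** from 13, LiN(i-Pr)2 and Me3SiCl in THF at −78 °C would give the O-silyl ketene acetal F1. Pd2(dba)3/P(t-Bu)3 with ZnF2 in DMF at 80 °C would then couple this latent enolate with the vinyl bromide without strong base (the fluoride-promoted palladium coupling of silyl ketene acetals with aryl and alkenyl halides is a known reaction type). A catalytic NaOt-Bu/t-BuOH treatment of the crude ester would settle C2, returning to the route at 15.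

**Step 5.**
- **Risk:** slow insertion, because the beta-carbon of 6 carries a doubly ortho-substituted aryl group. Protodeboronation of 7 could then outrun the addition, and the enantioselectivity could erode at the temperature needed.
- **Fallback:** move the hindrance from the acceptor to the nucleophile and take the configuration from an auxiliary. From 4, Mg and LiCl in THF would give arylmagnesium bromide F2. With CuBr·SMe2 in THF at −40 to 0 °C, F2 should add to cinnamoyl oxazolidinone F3 anti to the 4-phenyl group of the chelated s-cis conformer, giving imide F4 with (R) at C1. F3 is prepared from (2E)-3-[4-(benzyloxy)-3-methoxyphenyl]prop-2-enoic acid through its pivaloyl mixed anhydride and (4R)-4-phenyl-1,3-oxazolidin-2-one. LiOH/H2O2 would release acid F5, and Boc2O, DMAP and t-BuOH would give 8, which is hydrolysed to 9 as in the second stage of step 5.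

**Step 7.**
- **Risk:** incomplete discrimination between the two esters, that is, partial reduction of the tert-butyl ester or arrest at the aldehyde stage.
- **Fallback:** from 11, LiOH in THF/H2O at 0 °C would saponify only the ethyl ester to bromoacrylic acid F6. Isobutyl chloroformate and N-methylmorpholine in THF at −15 °C would give mixed anhydride F7, and NaBH4 in THF/H2O would reduce it to 12. A borohydride does not attack a tert-butyl ester.

**Step 11.**
- **Risk:** insufficient facial control if the catalyst deactivates before the hindered trisubstituted styrene is reduced, or if the benzyl ether oxygen at C10 competes for iridium; the intrinsic steric bias then gives the C3 epimer.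
- **Fallback:** steric control followed by epimerisation, starting one step earlier. From 15, LiN(i-Pr)2 in THF at −78 °C regenerates dienolate 14, and AcOH at −78 °C should protonate C2 anti to the C1 aryl group to give cis ester F8. In F8 both the aryl and ester groups shield the same face, so H2 over Pt/C in EtOAc should add from the other face and give the all-cis tetralin ester F9 with C3 correct. Catalytic NaOt-Bu in t-BuOH/THF would then epimerise C2 to the all-trans ester F10, with no alkene left to migrate, and LiAlH4 would give 17.

## Further compounds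

F1 | step 9 | O-trimethylsilyl O-tert-butyl ketene acetal of 13 | COc1cc([C@@H](C=C(O[Si](C)(C)C)OC(C)(C)C)c2c(/C=C(\Br)COCc3ccccc3)cc(OC)c(OCc3ccccc3)c2OC)ccc1OCc1ccccc1
F2 | step 5 | [3-(benzyloxy)-6-(1,3-dioxolan-2-yl)-2,4-dimethoxyphenyl]magnesium bromide | COc1cc(C2OCCO2)c([Mg]Br)c(OC)c1OCc1ccccc1
F3 | step 5 | (4R)-3-{(2E)-3-[4-(benzyloxy)-3-methoxyphenyl]prop-2-enoyl}-4-phenyl-1,3-oxazolidin-2-one | COc1cc(/C=C/C(=O)N2C(=O)OC[C@H]2c2ccccc2)ccc1OCc1ccccc1
F4 | step 5 | (4R)-3-{(3R)-3-[4-(benzyloxy)-3-methoxyphenyl]-3-[3-(benzyloxy)-6-(1,3-dioxolan-2-yl)-2,4-dimethoxyphenyl]propanoyl}-4-phenyl-1,3-oxazolidin-2-one | COc1cc([C@@H](CC(=O)N2C(=O)OC[C@H]2c2ccccc2)c2c(C3OCCO3)cc(OC)c(OCc3ccccc3)c2OC)ccc1OCc1ccccc1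
F5 | step 5 | (3R)-3-[4-(benzyloxy)-3-methoxyphenyl]-3-[3-(benzyloxy)-6-(1,3-dioxolan-2-yl)-2,4-dimethoxyphenyl]propanoic acid | COc1cc([C@@H](CC(=O)O)c2c(C3OCCO3)cc(OC)c(OCc3ccccc3)c2OC)ccc1OCc1ccccc1
F6 | step 7 | (2Z)-3-{4-(benzyloxy)-2-[(1R)-1-[4-(benzyloxy)-3-methoxyphenyl]-3-tert-butoxy-3-oxopropyl]-3,5-dimethoxyphenyl}-2-bromoprop-2-enoic acid | COc1cc([C@@H](CC(=O)OC(C)(C)C)c2c(/C=C(\Br)C(=O)O)cc(OC)c(OCc3ccccc3)c2OC)ccc1OCc1ccccc1
F7 | step 7 | isobutyl carbonic mixed anhydride of F6 | COc1cc([C@@H](CC(=O)OC(C)(C)C)c2c(/C=C(\Br)C(=O)OC(=O)OCC(C)C)cc(OC)c(OCc3ccccc3)c2OC)ccc1OCc1ccccc1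
F8 | step 11 | tert-butyl (1R,2R)-7-(benzyloxy)-1-[4-(benzyloxy)-3-methoxyphenyl]-3-[(benzyloxy)methyl]-6,8-dimethoxy-1,2-dihydronaphthalene-2-carboxylate (C2 epimer of 15) | COc1cc([C@@H]2c3c(cc(OC)c(OCc4ccccc4)c3OC)C=C(COCc3ccccc3)[C@@H]2C(=O)OC(C)(C)C)ccc1OCc1ccccc1
F9 | step 11 | tert-butyl (1R,2R,3S)-7-(benzyloxy)-1-[4-(benzyloxy)-3-methoxyphenyl]-3-[(benzyloxy)methyl]-6,8-dimethoxy-1,2,3,4-tetrahydronaphthalene-2-carboxylate (all-cis) | COc1cc([C@@H]2c3c(cc(OC)c(OCc4ccccc4)c3OC)C[C@H](COCc3ccccc3)[C@@H]2C(=O)OC(C)(C)C)ccc1OCc1ccccc1
F10 | step 11 | tert-butyl (1R,2S,3S)-7-(benzyloxy)-1-[4-(benzyloxy)-3-methoxyphenyl]-3-[(benzyloxy)methyl]-6,8-dimethoxy-1,2,3,4-tetrahydronaphthalene-2-carboxylate (all-trans) | COc1cc([C@@H]2c3c(cc(OC)c(OCc4ccccc4)c3OC)C[C@H](COCc3ccccc3)[C@H]2C(=O)OC(C)(C)C)ccc1OCc1ccccc1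
A1 | alternative 1 | 3,4-cis-3-[(benzyloxy)methyl]-4-[4-(benzyloxy)-3,5-dimethoxybenzyl]tetrahydrofuran-2-ol (lactol, anomeric mixture) | OC1OC[C@@H](Cc2cc(OC)c(OCc3ccccc3)c(OC)c2)[C@H]1COCc1ccccc1
A2 | alternative 1 | guaiacol (2-methoxyphenol) | COc1ccccc1O
A3 | alternative 1 | 18 carrying benzyl ethers at the C7 oxygen and the C9 oxygen | COc1cc([C@@H]2c3c(cc(OC)c(OCc4ccccc4)c3OC)C[C@H](CO)[C@H]2COCc2ccccc2)ccc1O
A4 | alternative 2 | [4-(benzyloxy)-3-methoxyphenyl][3-(benzyloxy)-2,4-dimethoxy-6-methylphenyl]methanone | COc1cc(C(=O)c2c(C)cc(OC)c(OCc3ccccc3)c2OC)ccc1OCc1ccccc1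
A5 | alternative 2 | bis[(2R)-1-methoxy-1-oxopropan-2-yl] (2E)-but-2-enedioate | COC(=O)[C@@H](C)OC(=O)/C=C/C(=O)O[C@H](C)C(=O)OC
A6 | alternative 2 | 1-hydroxy-1-aryl tetralin 2,3-trans bis-lactate diester, OH cis to the C2 ester | COc1cc([C@]2(O)c3c(cc(OC)c(OCc4ccccc4)c3OC)C[C@H](C(=O)O[C@H](C)C(=O)OC)[C@H]2C(=O)O[C@H](C)C(=O)OC)ccc1OCc1ccccc1
A7 | alternative 3 | trans-5-(benzyloxy)-3-[4-(benzyloxy)-3-methoxyphenyl]-2-{[(tert-butyldimethylsilyl)oxy]methyl}-4,6-dimethoxy-2,3-dihydro-1H-inden-1-one | COc1cc([C@@H]2c3c(cc(OC)c(OCc4ccccc4)c3OC)C(=O)[C@H]2CO[Si](C)(C)C(C)(C)C)ccc1OCc1ccccc1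
A8 | alternative 3 | trimethylsilyldiazomethane | C[Si](C)(C)C=[N+]=[N-]
A9 | alternative 3 | trans-1-aryl-2-(silyloxymethyl)tetralin-3-one (2-tetralone type) | COc1cc([C@@H]2c3c(cc(OC)c(OCc4ccccc4)c3OC)CC(=O)[C@H]2CO[Si](C)(C)C(C)(C)C)ccc1OCc1ccccc1
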